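**Retrosynthetic overview**
1. No C–C bond is made and no ring is formed: rings A, C and B all come intact in apigenin 1. The one skeletal bond to forge is the aryl C3'–O bond, made with the sulfate already on that oxygen.
2. Ring A is masked first: C6 and C8 of 1 are brominated (through monobromides 2 and 3) to give 6,8-dibromoapigenin 4. This blocks the only carbons that could compete and makes the ring A phenols poor nucleophiles.
3. Key disconnection C3'–OSO3H: the 4'-phenolate of 4 attacks peroxydisulfate through its ortho carbon (dienone 5) to give sulfate 6. The mechanism places the sulfate on the new 3'-oxygen and leaves 4'-OH free.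
4. Hydrogenolysis of the two C–Br bonds of 6 (through 7 and 8) gives the target 9.

Assumption: the target is achiral (no stereocentre, no stereogenic double bond), so there is nothing to control stereochemically; sulfate monoesters are written in the neutral hydrogen sulfate form of the target SMILES although they are handled as potassium salts.

**Step 1**
Reactants: 1 apigenin
Product: 4 6,8-dibromoapigenin, via 6-bromoapigenin 2 (not isolated), via 8-bromoapigenin 3 (not isolated)
Conditions: NBS (2.05 equiv), DMF, 0 °C → rt, 2 h; pour into water, filter, recrystallise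
Reagents that add atoms: N-bromosuccinimide (NBS), O=C1CCC(=O)N1Br
Why: Electrophilic aromatic bromination (SEAr): C6 and C8 lie ortho/para to the 5- and 7-hydroxyls of the phloroglucinol-type ring A and are far more nucleophilic than C3'/C5' of ring B, which is deactivated by conjugation with the pyranone, so two equivalents of NBS should stop at the 6,8-dibromide; no stereocentre is formed.

**Step 2**
Reactants: 4 6,8-dibromoapigenin
Product: 6 6,8-dibromoluteolin 3'-(hydrogen sulfate), via 3'-sulfooxy dienone tautomer 5 (not isolated)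
Conditions: K2S2O8 (1.1 equiv, slow addition), K2CO3/KHCO3 buffer (pH 9.5), H2O/MeCN 2:1, Ar, dark, 5 → 25 °C, 48 h; then pH 6.5, C18 chromatography (potassium salt; unreacted 4 recovered)
Reagents that add atoms: potassium peroxydisulfate K2S2O8, [K+].[K+].[O-]S(=O)(=O)OOS(=O)(=O)[O-]
Why: Proposed new method: a pKa-gated, halogen-blocked ortho C–H sulfoxylation of the ring B phenol of an otherwise unprotected polyhydroxyflavone, with the sulfate ester kept as the product. At pH 9.5 only 7-OH and 4'-OH are ionised (5-OH stays chelated to the carbonyl), and the 7-phenolate is a bromine-flanked vinylogous carboxylate whose ortho and para carbons are all substituted. The 4'-phenolate therefore attacks a peroxide oxygen of S2O8(2−) through C3' (its para carbon is C1', and C3'/C5' are equivalent), an SN2 displacement of sulfate at oxygen that gives dienone 5. Tautomerisation of 5 restores the arene with the sulfate on the new oxygen and 4'-OH free, so the transient sp3 centre at C3' is lost and no stereocentre remains. The closest known reaction type is the Elbs persulfate oxidation of phenols (and its nitrogen analogue, the Boyland–Sims oxidation), normally run in strong alkali, para-selective and followed by hydrolysis of the sulfate.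

**Step 3**
Reactants: 6 6,8-dibromoluteolin 3'-(hydrogen sulfate)
Product: 9 luteolin 3'-sulfate, via 6-bromoluteolin 3'-sulfate 7 (not isolated), via 8-bromoluteolin 3'-sulfate 8 (not isolated)
Conditions: H2 (1 atm), 10 wt % Pd/C, K2CO3 (3 equiv), MeOH/H2O 4:1, rt, 2–4 h (stop when 7 and 8 are consumed); filter, neutralise to pH 6–7, C18 or Sephadex LH-20 (potassium salt; brief cold H+ resin gives the free acid form)
Reagents that add atoms: none
Why: Palladium-catalysed hydrogenolysis (hydrodehalogenation) cleaves aryl C–Br bonds much faster than it reduces the vinylogous-ester C2=C3 bond of a flavone, and the carbonate traps HBr so the acid-labile but base-stable aryl sulfate survives; no stereocentre is involved.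

**Compound list**
1 | apigenin [5,7-dihydroxy-2-(4-hydroxyphenyl)chromen-4-one] | O=c1cc(-c2ccc(O)cc2)oc2cc(O)cc(O)c12 | starting material
2 | 6-bromoapigenin [6-bromo-5,7-dihydroxy-2-(4-hydroxyphenyl)chromen-4-one] | O=c1cc(-c2ccc(O)cc2)oc2cc(O)c(Br)c(O)c12 | intermediate
3 | 8-bromoapigenin [8-bromo-5,7-dihydroxy-2-(4-hydroxyphenyl)chromen-4-one] | O=c1cc(-c2ccc(O)cc2)oc2c(Br)c(O)cc(O)c12 | intermediate
4 | 6,8-dibromoapigenin [6,8-dibromo-5,7-dihydroxy-2-(4-hydroxyphenyl)chromen-4-one] | O=c1cc(-c2ccc(O)cc2)oc2c(Br)c(O)c(Br)c(O)c12 | intermediate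
5 | 3'-sulfooxy dienone tautomer [6,8-dibromo-5,7-dihydroxy-2-[4-oxo-3-(sulfooxy)cyclohexa-1,5-dien-1-yl]chromen-4-one; racemic, transient] | O=c1cc(C2=CC(OS(=O)(=O)O)C(=O)C=C2)oc2c(Br)c(O)c(Br)c(O)c12 | intermediate
6 | 6,8-dibromoluteolin 3'-(hydrogen sulfate) [6,8-dibromo-5,7-dihydroxy-2-(4-hydroxy-3-sulfooxyphenyl)chromen-4-one] | O=c1cc(-c2ccc(O)c(OS(=O)(=O)O)c2)oc2c(Br)c(O)c(Br)c(O)c12 | intermediate
7 | 6-bromoluteolin 3'-sulfate [6-bromo-5,7-dihydroxy-2-(4-hydroxy-3-sulfooxyphenyl)chromen-4-one] | O=c1cc(-c2ccc(O)c(OS(=O)(=O)O)c2)oc2cc(O)c(Br)c(O)c12 | intermediate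
8 | 8-bromoluteolin 3'-sulfate [8-bromo-5,7-dihydroxy-2-(4-hydroxy-3-sulfooxyphenyl)chromen-4-one] | O=c1cc(-c2ccc(O)c(OS(=O)(=O)O)c2)oc2c(Br)c(O)cc(O)c12 | intermediate
9 | luteolin 3'-sulfate [5,7-dihydroxy-2-(4-hydroxy-3-sulfooxyphenyl)chromen-4-one; achiral] | O=c1cc(-c2ccc(O)c(OS(=O)(=O)O)c2)oc2cc(O)cc(O)c12 | target

**Total step count:** 3. **Longest linear sequence:** 3 steps (1 → 4 → 6 → 9).

**Steps most likely to fail (most risky first)**

Step 2 (the proposed new sulfoxylation). Ortho attack on a conjugated, deactivated phenolate may be slow. Radical over-oxidation, a second sulfoxylation at C5' and ipso chemistry on ring A are the likely side paths. The fallback uses only known reactions and makes the S–O bond instead of the C–O bond; it sets out from 4 and comes back to the route at 6. IBX ortho-oxygenation of the ring B phenol (IBX, DMF, rt) gives 6,8-dibromoapigenin ring B ortho-quinone F1, which is reduced in the same flask with aqueous Na2S2O4 to 6,8-dibromoluteolin F2. Allyl bromide (2.1 equiv), K2CO3, DMF, rt alkylates the two most acidic hydroxyls to give 7,4'-di-O-allyl-6,8-dibromoluteolin F3; the 4'-OH of a flavone catechol is more acidic than the 3'-OH, and 5-OH is chelated. SO3·pyridine in pyridine sulfates the remaining free 3'-OH to give 7,4'-di-O-allyl-6,8-dibromoluteolin 3'-(hydrogen sulfate) F4. Pd(PPh3)4 (5 mol %) and morpholine in THF/MeOH at rt then remove the allyl groups one after the other, by way of 7-O-allyl-6,8-dibromoluteolin 3'-(hydrogen sulfate) F5 or 4'-O-allyl-6,8-dibromoluteolin 3'-(hydrogen sulfate) F6, and deliver 6, from which step 3 continues unchanged.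

Step 1 (site-selective dibromination). Bromination of ring B (C3') or of C3 could compete and give mixtures that are hard to separate. The fallback replaces carbon blocking by oxygen protection plus pKa control; it sets out from 1 and comes back to the route at 9. BnBr (1.0 equiv), KHCO3, DMF, rt alkylates the most acidic hydroxyl to give 7-O-benzylapigenin F7. The sulfoxylation of step 2 is then run at pH 9.0, where the chelated 5-OH (pKa above 11) stays protonated, so C8 is not activated by a phenolate and the 4'-phenolate is the only reactive nucleophile. It gives, through 7-O-benzyl 3'-sulfooxy dienone tautomer F8, 7-O-benzylluteolin 3'-(hydrogen sulfate) F9. H2 (1 atm), Pd/C, KHCO3, MeOH cleaves the single benzyl ether and gives 9.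

Step 3 (hydrodebromination). The risks are over-reduction of the C2=C3 bond to the flavanone and a sluggish second C–Br cleavage. The fallback avoids hydrogen altogether; it sets out from 6 and comes back to the route at 9, again passing through 7 or 8. Na2SO3 (excess) in aqueous NaHCO3 at 60 °C removes the bromines by halophilic attack of sulfite on the keto tautomers of ring A, a reductive debromination known for bromophloroglucinols and bromoresorcinols. The medium is neutral to basic, so the aryl sulfate is safe, and the C2=C3 bond cannot be reduced. It makes no new compound.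

**Further compounds**
F1 | step 2 | 6,8-dibromoapigenin ring B ortho-quinone [6,8-dibromo-2-(3,4-dioxocyclohexa-1,5-dien-1-yl)-5,7-dihydroxychromen-4-one] | O=c1cc(C2=CC(=O)C(=O)C=C2)oc2c(Br)c(O)c(Br)c(O)c12
F2 | step 2 | 6,8-dibromoluteolin [6,8-dibromo-2-(3,4-dihydroxyphenyl)-5,7-dihydroxychromen-4-one] | O=c1cc(-c2ccc(O)c(O)c2)oc2c(Br)c(O)c(Br)c(O)c12
F3 | step 2 | 7,4'-di-O-allyl-6,8-dibromoluteolin | O=c1cc(-c2ccc(OCC=C)c(O)c2)oc2c(Br)c(OCC=C)c(Br)c(O)c12
F4 | step 2 | 7,4'-di-O-allyl-6,8-dibromoluteolin 3'-(hydrogen sulfate) | O=c1cc(-c2ccc(OCC=C)c(OS(=O)(=O)O)c2)oc2c(Br)c(OCC=C)c(Br)c(O)c12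
F5 | step 2 | 7-O-allyl-6,8-dibromoluteolin 3'-(hydrogen sulfate) | O=c1cc(-c2ccc(O)c(OS(=O)(=O)O)c2)oc2c(Br)c(OCC=C)c(Br)c(O)c12
F6 | step 2 | 4'-O-allyl-6,8-dibromoluteolin 3'-(hydrogen sulfate) | O=c1cc(-c2ccc(OCC=C)c(OS(=O)(=O)O)c2)oc2c(Br)c(O)c(Br)c(O)c12
F7 | step 1 | 7-O-benzylapigenin [7-(benzyloxy)-5-hydroxy-2-(4-hydroxyphenyl)chromen-4-one] | O=c1cc(-c2ccc(O)cc2)oc2cc(OCc3ccccc3)cc(O)c12
F8 | step 1 | 7-O-benzyl 3'-sulfooxy dienone tautomer [7-(benzyloxy)-5-hydroxy-2-[4-oxo-3-(sulfooxy)cyclohexa-1,5-dien-1-yl]chromen-4-one; racemic, transient] | O=c1cc(C2=CC(OS(=O)(=O)O)C(=O)C=C2)oc2cc(OCc3ccccc3)cc(O)c12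
F9 | step 1 | 7-O-benzylluteolin 3'-(hydrogen sulfate) [7-(benzyloxy)-5-hydroxy-2-(4-hydroxy-3-sulfooxyphenyl)chromen-4-one] | O=c1cc(-c2ccc(O)c(OS(=O)(=O)O)c2)oc2cc(OCc3ccccc3)cc(O)c12
F0 | step 3 | none | none
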